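The γ-butyrolactone is disconnected at its C3–C4 bond (C3 = the α-carbon carrying the ring B benzyl group, C4 = the β-carbon). A chiral dirhodium carboxamidate carbene from an achiral 3-arylpropyl diazoacetate inserts into the prochiral CH2 that becomes C4, closing the lactone and setting its stereocentre in one operation. The feature exploited is that C4 is the middle carbon of an ArCH2–CH–CH2O unit, i.e. of a 3-arylpropanol. The dihydrobenzofuran is then grown on the aryl bromide by an auxiliary-controlled aldol and cationic cyclisation, C3 is alkylated trans with a benzylic bromide whose anti-diol comes from a second aldol, and six silyl ethers are removed together.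

Key step: step 4

Ring labels: ring A = guaiacyl ring on the carbinol carbon of the diol unit; ring B = arene carrying the diol chain and the CH2 to lactone C3; ring C = benzo ring of the dihydrobenzofuran; ring D = its 2-aryl ring.

Remark on the chemistry (assumptions):
- Rh2(4R-MPPIM)4, dirhodium tetrakis[methyl (4R)-2-oxo-1-(3-phenylpropanoyl)imidazolidine-4-carboxylate], is taken to deliver the (R)-lactone; the mirror-image catalyst would serve otherwise.
- The magnesium-catalysed anti-aldol is taken to follow the chelated-enolate sense (attack anti to the auxiliary benzyl group).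
- Compound 7 is taken as a catalogue compound.
- The Reformatsky reagent 8 is made as one batch, kept as a cold THF solution under argon, and drawn on for the two cross-couplings (steps 6 and 13), which are run side by side.

Step 1
Reactants: 1 3-(4-hydroxy-3-methoxyphenyl)propan-1-ol (dihydroconiferyl alcohol)
Product: 2 3-(3-bromo-4-hydroxy-5-methoxyphenyl)propan-1-ol
Conditions: NBS, i-Pr2NH (cat.), CH2Cl2, 0 °C
Reagents that add atoms: N-bromosuccinimide, O=C1CCC(=O)N1Br
Why: Amine-mediated ortho-selective electrophilic bromination of a phenol; the para position is blocked by the side chain, so bromine should enter the free position ortho to the hydroxyl.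

Step 2
Reactants: 2 3-(3-bromo-4-hydroxy-5-methoxyphenyl)propan-1-ol
Product: 3 3-[3-bromo-5-methoxy-4-(methoxymethoxy)phenyl]propan-1-ol
Conditions: MOMCl, K2CO3, acetone, 0 °C to rt
Reagents that add atoms: chloromethyl methyl ether, COCCl
Why: Williamson-type O-alkylation of the phenoxide that the weak base forms selectively, leaving the primary alcohol free; the MOM ether masks the phenol and later serves as the acid-labile trigger of step 9.

Step 3
Reactants: 3 3-[3-bromo-5-methoxy-4-(methoxymethoxy)phenyl]propan-1-ol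
Product: 5 3-[3-bromo-5-methoxy-4-(methoxymethoxy)phenyl]propyl diazoacetate, via tosylhydrazone ester 4 (not isolated)
Conditions: TsNHN=CHCOCl, PhNMe2, CH2Cl2, 0 °C; then Et3N, 0 °C to rt
Reagents that add atoms: glyoxylic acid chloride p-toluenesulfonylhydrazone, Cc1ccc(cc1)S(=O)(=O)NN=CC(Cl)=O
Why: Diazoacetate synthesis by acylation of the alcohol followed by base-induced Bamford–Stevens-type loss of p-toluenesulfinate from the glyoxylate hydrazone.

Step 4
Reactants: 5 3-[3-bromo-5-methoxy-4-(methoxymethoxy)phenyl]propyl diazoacetate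
Product: 6 (4R)-4-{[3-bromo-5-methoxy-4-(methoxymethoxy)phenyl]methyl}oxolan-2-one
Conditions: Rh2(4R-MPPIM)4 (1 mol %), CH2Cl2, reflux, slow addition of 5
Reagents that add atoms: none
Why: Loss of N2 at the dirhodium core gives an electrophilic rhodium carbene that inserts into a C–H bond of the chain methylene β to the ester oxygen through a three-centre, hydride-transfer-like transition state, forming the C3–C4 bond of the lactone. The closest known reaction type is the dirhodium carboxamidate-catalysed enantioselective intramolecular C–H insertion of 3-arylpropyl diazoacetates to β-benzyl-γ-butyrolactones. The oxolan-2-one ring closes by 1,5-C–H insertion, the five-membered mode that acceptor carbenes normally prefer. The new stereocentre C4 is set by the catalyst alone, since the substrate is achiral: the chiral carboxamidate ligands differentiate the two enantiotopic C–H bonds, and the (4R) ligand set is expected to give the (R)-lactone. The step needs regioselectivity for this methylene over the benzylic CH2 (six-membered insertion), the OCH2 (four-membered) and the MOM C–H bonds, and chemoselectivity over aromatic cycloaddition and carbene dimerisation; the ester tether, the low electrophilicity of the carboxamidate carbene, the brominated (less electron-rich) arene and slow addition should secure these.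

Step 5
Reactants: 7 (4S)-4-benzyl-3-(bromoacetyl)-1,3-oxazolidin-2-one
Product: 8 bromozinc (Reformatsky) enolate of 7 (THF solution)
Conditions: Zn dust (activated with BrCH2CH2Br and Me3SiCl), THF, 0 °C to rt; solution decanted from excess zinc, titrated and kept cold under argon
Reagents that add atoms: zinc, [Zn]
Why: Reformatsky reagent formation by oxidative insertion of zinc metal into the activated C–Br bond α to the imide carbonyl; the auxiliary stereocentre is not involved, and the single batch supplies both cross-couplings.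

Step 6
Reactants: 6 (4R)-4-{[3-bromo-5-methoxy-4-(methoxymethoxy)phenyl]methyl}oxolan-2-one; 8 bromozinc (Reformatsky) enolate of 7 (THF solution)
Product: 9 (4S)-4-benzyl-3-{[3-methoxy-2-(methoxymethoxy)-5-{[(3R)-5-oxooxolan-3-yl]methyl}phenyl]acetyl}-1,3-oxazolidin-2-one
Conditions: Pd(dba)2 (5 mol %), P(t-Bu)3 (5 mol %), THF, rt to 50 °C
Reagents that add atoms: none
Why: Negishi-type α-arylation of a Reformatsky reagent under zerovalent palladium catalysis; the neutral zinc enolate should couple with the aryl bromide without attacking or enolising the lactone, and no stereocentre is touched.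

Step 7
Reactants: 10 vanillin
Product: 11 3-methoxy-4-(triisopropylsilyloxy)benzaldehyde
Conditions: i-Pr3SiCl, imidazole, DMF, rt
Reagents that add atoms: chlorotriisopropylsilane, CC(C)[Si](Cl)(C(C)C)C(C)C
Why: Standard phenol silylation; the bulky triisopropylsilyl ether is chosen to survive the borohydride, acid and base steps that follow.

Step 8
Reactants: 9 (4S)-4-benzyl-3-{[3-methoxy-2-(methoxymethoxy)-5-{[(3R)-5-oxooxolan-3-yl]methyl}phenyl]acetyl}-1,3-oxazolidin-2-one; 11 3-methoxy-4-(triisopropylsilyloxy)benzaldehyde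
Product: 13 (4S)-4-benzyl-3-[(2S,3S)-3-hydroxy-2-[3-methoxy-2-(methoxymethoxy)-5-{[(3R)-5-oxooxolan-3-yl]methyl}phenyl]-3-[3-methoxy-4-(triisopropylsilyloxy)phenyl]propanoyl]-1,3-oxazolidin-2-one, via Z boron enolate 12 (not isolated)
Conditions: Bu2BOTf, i-Pr2NEt, CH2Cl2, −78 to 0 °C; 11, −78 to 0 °C; then pH 7 buffer, MeOH, H2O2, 0 °C
Reagents that add atoms: none
Why: Evans syn-aldol reaction: the Z boron enolate, formed from the imide selectively over the lactone, reacts through a closed chair transition state on the face away from the auxiliary benzyl group, which should set the carbon that becomes C3 of the dihydrobenzofuran (the carbinol configuration is not needed later).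

Step 9
Reactants: 13 the syn-aldol adduct of step 8
Product: 14 (4S)-4-benzyl-3-{[(2S,3S)-7-methoxy-2-[3-methoxy-4-(triisopropylsilyloxy)phenyl]-5-{[(3R)-5-oxooxolan-3-yl]methyl}-2,3-dihydro-1-benzofuran-3-yl]carbonyl}-1,3-oxazolidin-2-one (2,3-trans)
Conditions: CF3CO2H, CH2Cl2, 0 °C to rt
Reagents that add atoms: none
Why: Acid-mediated cationic cyclisation: the electron-rich benzylic alcohol ionises to a p-silyloxybenzyl cation that the ortho oxygen captures with loss of the MOM group, and the five-membered ring should close 2,3-trans under kinetic and thermodynamic control, so C2 follows from the auxiliary-set C3.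

Step 10
Reactants: 14 the trans-dihydrobenzofuran imide of step 9
Product: 15 (4R)-4-{[(2S,3R)-3-(hydroxymethyl)-7-methoxy-2-[3-methoxy-4-(triisopropylsilyloxy)phenyl]-2,3-dihydro-1-benzofuran-5-yl]methyl}oxolan-2-one
Conditions: NaBH4, THF/H2O, 0 °C
Reagents that add atoms: none
Why: Reductive removal of the Evans auxiliary by borohydride at the activated exocyclic imide carbonyl, which is far more electrophilic than the γ-lactone, so the lactone should survive at low temperature; no stereocentre is touched.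

Step 11
Reactants: 15 the primary alcohol of step 10
Product: 16 (4R)-4-{[(2S,3R)-3-{[(tert-butyldimethylsilyl)oxy]methyl}-7-methoxy-2-[3-methoxy-4-(triisopropylsilyloxy)phenyl]-2,3-dihydro-1-benzofuran-5-yl]methyl}oxolan-2-one
Conditions: t-BuMe2SiCl, imidazole, DMF, rt
Reagents that add atoms: tert-butylchlorodimethylsilane, CC(C)(C)[Si](C)(C)Cl
Why: Silylation of the primary alcohol so that no acidic OH interferes with the enolate alkylation of step 19.

Step 12
Reactants: 17 methyl 3-bromo-4-hydroxy-5-methoxybenzoate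
Product: 18 methyl 3-bromo-4-[(tert-butyldimethylsilyl)oxy]-5-methoxybenzoate
Conditions: t-BuMe2SiCl, imidazole, DMF, rt
Reagents that add atoms: tert-butylchlorodimethylsilane, CC(C)(C)[Si](C)(C)Cl
Why: Silylation of the hindered phenol, which the zinc enolate of step 13 and the later enolisation would not tolerate in free form.

Step 13
Reactants: 18 methyl 3-bromo-4-[(tert-butyldimethylsilyl)oxy]-5-methoxybenzoate; 8 bromozinc (Reformatsky) enolate of 7 (THF solution)
Product: 19 methyl 3-{2-[(4S)-4-benzyl-2-oxo-1,3-oxazolidin-3-yl]-2-oxoethyl}-4-[(tert-butyldimethylsilyl)oxy]-5-methoxybenzoate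
Conditions: Pd(dba)2 (5 mol %), P(t-Bu)3 (5 mol %), THF, rt to 50 °C
Reagents that add atoms: none
Why: The same Negishi-type α-arylation of the Reformatsky reagent as in step 6, with a second portion of the solution of 8; the zinc enolate does not add to the methyl benzoate.

Step 14
Reactants: 19 the arylacetyl imide of step 13; 11 3-methoxy-4-(triisopropylsilyloxy)benzaldehyde
Product: 21 methyl 3-{(2R,3S)-1-[(4S)-4-benzyl-2-oxo-1,3-oxazolidin-3-yl]-3-hydroxy-3-[3-methoxy-4-(triisopropylsilyloxy)phenyl]-1-oxopropan-2-yl}-4-[(tert-butyldimethylsilyl)oxy]-5-methoxybenzoate, via trimethylsilyl ether 20 (not isolated)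
Conditions: MgCl2 (20 mol %), Et3N, Me3SiCl, EtOAc, rt; then 1 M HCl/THF, 0 °C
Reagents that add atoms: none
Why: Magnesium halide-catalysed direct anti-aldol reaction of an Evans imide: soft enolisation gives a chelated Z magnesium enolate that reacts through a boat-like transition state on the face away from the auxiliary benzyl group, silylation of the aldolate turning the catalyst over, which should set both centres of the anti (1S,2S) diol unit.

Step 15
Reactants: 21 the anti-aldol adduct of step 14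
Product: 22 methyl 4-[(tert-butyldimethylsilyl)oxy]-3-{(1S,2S)-1,3-dihydroxy-1-[3-methoxy-4-(triisopropylsilyloxy)phenyl]propan-2-yl}-5-methoxybenzoate
Conditions: NaBH4, THF/H2O, 0 °C
Reagents that add atoms: none
Why: Borohydride removal of the auxiliary at the activated imide carbonyl, chemoselective over the methyl benzoate, with no change at the two stereocentres.

Step 16
Reactants: 22 the 1,3-diol of step 15
Product: 23 methyl 4-[(tert-butyldimethylsilyl)oxy]-3-{(1S,2S)-1,3-bis[(tert-butyldimethylsilyl)oxy]-1-[3-methoxy-4-(triisopropylsilyloxy)phenyl]propan-2-yl}-5-methoxybenzoate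
Conditions: t-BuMe2SiOTf (excess), 2,6-lutidine, CH2Cl2, −78 to 0 °C
Reagents that add atoms: tert-butyldimethylsilyl trifluoromethanesulfonate, CC(C)(C)[Si](C)(C)OS(=O)(=O)C(F)(F)F
Why: Exhaustive silylation of both alcohols with the reactive triflate; because every oxygen ends up silylated, any phenol-to-alkoxide silyl migration in step 15 is harmless.

Step 17
Reactants: 23 the methyl benzoate of step 16
Product: 24 {4-[(tert-butyldimethylsilyl)oxy]-3-{(1S,2S)-1,3-bis[(tert-butyldimethylsilyl)oxy]-1-[3-methoxy-4-(triisopropylsilyloxy)phenyl]propan-2-yl}-5-methoxyphenyl}methanol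
Conditions: i-Bu2AlH, CH2Cl2, −78 to 0 °C; aq. potassium sodium tartrate work-up
Reagents that add atoms: none
Why: Hydride reduction of the aryl ester to the benzylic alcohol; silyl ethers are inert to the aluminium hydride.

Step 18
Reactants: 24 the benzylic alcohol of step 17
Product: 25 4-(bromomethyl)-2-{(1S,2S)-1,3-bis[(tert-butyldimethylsilyl)oxy]-1-[3-methoxy-4-(triisopropylsilyloxy)phenyl]propan-2-yl}-1-[(tert-butyldimethylsilyl)oxy]-6-methoxybenzene
Conditions: CBr4, PPh3, CH2Cl2, 0 °C; used at once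
Reagents that add atoms: carbon tetrabromide, BrC(Br)(Br)Br
Why: Appel reaction under neutral conditions converts the primary benzylic alcohol into the bromide without disturbing silyl ethers or the benzylic silyloxy stereocentre.

Step 19
Reactants: 16 the silylated dihydrobenzofuran lactone of step 11; 25 the benzylic bromide of step 18
Product: 27 hexasilyl ether of the target (3R,4R-trans lactone), via lithium enolate 26 (not isolated)
Conditions: LiN(SiMe3)2, THF, −78 °C; then 25, DMPU, −78 to −30 °C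
Reagents that add atoms: none
Why: Alkylation of the lactone lithium enolate: the electrophile approaches the face opposite the C4 substituent, which should give the 3,4-trans (3R,4R) lactone, as is general for β-benzylbutyrolactone enolates.

Step 20
Reactants: 27 hexasilyl ether of the target
Product: 28 the target, (3R,4R)-3-{[3-{(1S,2S)-1,3-dihydroxy-1-(4-hydroxy-3-methoxyphenyl)propan-2-yl}-4-hydroxy-5-methoxyphenyl]methyl}-4-{[(2S,3R)-2-(4-hydroxy-3-methoxyphenyl)-3-(hydroxymethyl)-7-methoxy-2,3-dihydro-1-benzofuran-5-yl]methyl}oxolan-2-one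
Conditions: Bu4NF, AcOH, THF, 0 °C to rt
Reagents that add atoms: none
Why: Fluoride-mediated desilylation removes all six silyl ethers in one operation; the acetic acid buffer keeps the medium near neutral, which should avoid acid-induced closure of the ring B phenol onto the benzylic carbinol and base-induced lactone opening.

Compound list

1 | 3-(4-hydroxy-3-methoxyphenyl)propan-1-ol | COc1cc(CCCO)ccc1O | starting material
2 | 3-(3-bromo-4-hydroxy-5-methoxyphenyl)propan-1-ol | COc1cc(CCCO)cc(Br)c1O | intermediate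
3 | 3-[3-bromo-5-methoxy-4-(methoxymethoxy)phenyl]propan-1-ol | COCOc1c(Br)cc(CCCO)cc1OC | intermediate
4 | 3-[3-bromo-5-methoxy-4-(methoxymethoxy)phenyl]propyl glyoxylate p-toluenesulfonylhydrazone | COCOc1c(Br)cc(CCCOC(=O)C=NNS(=O)(=O)c2ccc(C)cc2)cc1OC | intermediate (not isolated)
5 | 3-[3-bromo-5-methoxy-4-(methoxymethoxy)phenyl]propyl diazoacetate | COCOc1c(Br)cc(CCCOC(=O)C=[N+]=[N-])cc1OC | intermediate
6 | (4R)-4-{[3-bromo-5-methoxy-4-(methoxymethoxy)phenyl]methyl}oxolan-2-one | COCOc1c(Br)cc(C[C@H]2COC(=O)C2)cc1OC | intermediate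
7 | (4S)-4-benzyl-3-(bromoacetyl)-1,3-oxazolidin-2-one | O=C(CBr)N1[C@@H](Cc2ccccc2)COC1=O | starting material
8 | bromozinc (Reformatsky) enolate of 7 (THF solution) | Br[Zn]CC(=O)N1[C@@H](Cc2ccccc2)COC1=O | intermediate
9 | (4S)-4-benzyl-3-{[3-methoxy-2-(methoxymethoxy)-5-{[(3R)-5-oxooxolan-3-yl]methyl}phenyl]acetyl}-1,3-oxazolidin-2-one | COCOc1c(CC(=O)N2[C@@H](Cc3ccccc3)COC2=O)cc(C[C@H]2COC(=O)C2)cc1OC | intermediate
10 | vanillin | COc1cc(C=O)ccc1O | starting material
11 | 3-methoxy-4-(triisopropylsilyloxy)benzaldehyde | COc1cc(C=O)ccc1O[Si](C(C)C)(C(C)C)C(C)C | intermediate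
12 | Z di-n-butylboron enolate of 9 | CCCCB(CCCC)O/C(=C\c1cc(C[C@H]2COC(=O)C2)cc(OC)c1OCOC)N1[C@@H](Cc2ccccc2)COC1=O | intermediate (not isolated)
13 | (4S)-4-benzyl-3-[(2S,3S)-3-hydroxy-2-[3-methoxy-2-(methoxymethoxy)-5-{[(3R)-5-oxooxolan-3-yl]methyl}phenyl]-3-[3-methoxy-4-(triisopropylsilyloxy)phenyl]propanoyl]-1,3-oxazolidin-2-one | O=C(N1[C@@H](Cc2ccccc2)COC1=O)[C@@H](c1cc(C[C@H]2COC(=O)C2)cc(OC)c1OCOC)[C@H](O)c1ccc(O[Si](C(C)C)(C(C)C)C(C)C)c(OC)c1 | intermediate
14 | (4S)-4-benzyl-3-{[(2S,3S)-7-methoxy-2-[3-methoxy-4-(triisopropylsilyloxy)phenyl]-5-{[(3R)-5-oxooxolan-3-yl]methyl}-2,3-dihydro-1-benzofuran-3-yl]carbonyl}-1,3-oxazolidin-2-one | O=C1OC[C@H](Cc2cc(OC)c3c(c2)[C@H](C(=O)N4[C@@H](Cc5ccccc5)COC4=O)[C@@H](c6ccc(O[Si](C(C)C)(C(C)C)C(C)C)c(OC)c6)O3)C1 | intermediate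
15 | (4R)-4-{[(2S,3R)-3-(hydroxymethyl)-7-methoxy-2-[3-methoxy-4-(triisopropylsilyloxy)phenyl]-2,3-dihydro-1-benzofuran-5-yl]methyl}oxolan-2-one | O=C1OC[C@H](Cc2cc(OC)c3c(c2)[C@H](CO)[C@@H](c4ccc(O[Si](C(C)C)(C(C)C)C(C)C)c(OC)c4)O3)C1 | intermediate
16 | (4R)-4-{[(2S,3R)-3-{[(tert-butyldimethylsilyl)oxy]methyl}-7-methoxy-2-[3-methoxy-4-(triisopropylsilyloxy)phenyl]-2,3-dihydro-1-benzofuran-5-yl]methyl}oxolan-2-one | O=C1OC[C@H](Cc2cc(OC)c3c(c2)[C@H](CO[Si](C)(C)C(C)(C)C)[C@@H](c4ccc(O[Si](C(C)C)(C(C)C)C(C)C)c(OC)c4)O3)C1 | intermediate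
17 | methyl 3-bromo-4-hydroxy-5-methoxybenzoate | COC(=O)c1cc(Br)c(O)c(OC)c1 | starting material
18 | methyl 3-bromo-4-[(tert-butyldimethylsilyl)oxy]-5-methoxybenzoate | COC(=O)c1cc(Br)c(O[Si](C)(C)C(C)(C)C)c(OC)c1 | intermediate
19 | methyl 3-{2-[(4S)-4-benzyl-2-oxo-1,3-oxazolidin-3-yl]-2-oxoethyl}-4-[(tert-butyldimethylsilyl)oxy]-5-methoxybenzoate | COC(=O)c1cc(CC(=O)N2[C@@H](Cc3ccccc3)COC2=O)c(O[Si](C)(C)C(C)(C)C)c(OC)c1 | intermediate
20 | trimethylsilyl ether of 21 | O=C(N1[C@@H](Cc2ccccc2)COC1=O)[C@H](c1cc(C(=O)OC)cc(OC)c1O[Si](C)(C)C(C)(C)C)[C@H](O[Si](C)(C)C)c1ccc(O[Si](C(C)C)(C(C)C)C(C)C)c(OC)c1 | intermediate (not isolated)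
21 | methyl 3-{(2R,3S)-1-[(4S)-4-benzyl-2-oxo-1,3-oxazolidin-3-yl]-3-hydroxy-3-[3-methoxy-4-(triisopropylsilyloxy)phenyl]-1-oxopropan-2-yl}-4-[(tert-butyldimethylsilyl)oxy]-5-methoxybenzoate | O=C(N1[C@@H](Cc2ccccc2)COC1=O)[C@H](c1cc(C(=O)OC)cc(OC)c1O[Si](C)(C)C(C)(C)C)[C@H](O)c1ccc(O[Si](C(C)C)(C(C)C)C(C)C)c(OC)c1 | intermediate
22 | methyl 4-[(tert-butyldimethylsilyl)oxy]-3-{(1S,2S)-1,3-dihydroxy-1-[3-methoxy-4-(triisopropylsilyloxy)phenyl]propan-2-yl}-5-methoxybenzoate | OC[C@H](c1cc(C(=O)OC)cc(OC)c1O[Si](C)(C)C(C)(C)C)[C@H](O)c1ccc(O[Si](C(C)C)(C(C)C)C(C)C)c(OC)c1 | intermediate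
23 | methyl 4-[(tert-butyldimethylsilyl)oxy]-3-{(1S,2S)-1,3-bis[(tert-butyldimethylsilyl)oxy]-1-[3-methoxy-4-(triisopropylsilyloxy)phenyl]propan-2-yl}-5-methoxybenzoate | CC(C)(C)[Si](C)(C)OC[C@H](c1cc(C(=O)OC)cc(OC)c1O[Si](C)(C)C(C)(C)C)[C@H](O[Si](C)(C)C(C)(C)C)c1ccc(O[Si](C(C)C)(C(C)C)C(C)C)c(OC)c1 | intermediate
24 | {4-[(tert-butyldimethylsilyl)oxy]-3-{(1S,2S)-1,3-bis[(tert-butyldimethylsilyl)oxy]-1-[3-methoxy-4-(triisopropylsilyloxy)phenyl]propan-2-yl}-5-methoxyphenyl}methanol | CC(C)(C)[Si](C)(C)OC[C@H](c1cc(CO)cc(OC)c1O[Si](C)(C)C(C)(C)C)[C@H](O[Si](C)(C)C(C)(C)C)c1ccc(O[Si](C(C)C)(C(C)C)C(C)C)c(OC)c1 | intermediate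
25 | 4-(bromomethyl)-2-{(1S,2S)-1,3-bis[(tert-butyldimethylsilyl)oxy]-1-[3-methoxy-4-(triisopropylsilyloxy)phenyl]propan-2-yl}-1-[(tert-butyldimethylsilyl)oxy]-6-methoxybenzene | CC(C)(C)[Si](C)(C)OC[C@H](c1cc(CBr)cc(OC)c1O[Si](C)(C)C(C)(C)C)[C@H](O[Si](C)(C)C(C)(C)C)c1ccc(O[Si](C(C)C)(C(C)C)C(C)C)c(OC)c1 | intermediate
26 | lithium enolate of 16 | [Li]OC1=C[C@@H](Cc2cc(OC)c3c(c2)[C@H](CO[Si](C)(C)C(C)(C)C)[C@@H](c4ccc(O[Si](C(C)C)(C(C)C)C(C)C)c(OC)c4)O3)CO1 | intermediate (not isolated)
27 | hexasilyl ether of the target (four tert-butyldimethylsilyl and two triisopropylsilyl groups; 3R,4R lactone) | COc1cc([C@@H](O[Si](C)(C)C(C)(C)C)[C@H](CO[Si](C)(C)C(C)(C)C)c2cc(C[C@H]3C(=O)OC[C@@H]3Cc3cc(OC)c4c(c3)[C@H](CO[Si](C)(C)C(C)(C)C)[C@@H](c3ccc(O[Si](C(C)C)(C(C)C)C(C)C)c(OC)c3)O4)cc(OC)c2O[Si](C)(C)C(C)(C)C)ccc1O[Si](C(C)C)(C(C)C)C(C)C | intermediate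
28 | (3R,4R)-3-{[3-{(1S,2S)-1,3-dihydroxy-1-(4-hydroxy-3-methoxyphenyl)propan-2-yl}-4-hydroxy-5-methoxyphenyl]methyl}-4-{[(2S,3R)-2-(4-hydroxy-3-methoxyphenyl)-3-(hydroxymethyl)-7-methoxy-2,3-dihydro-1-benzofuran-5-yl]methyl}oxolan-2-one | COc1cc([C@@H](O)[C@H](CO)c2cc(C[C@H]3C(=O)OC[C@@H]3Cc3cc(OC)c4c(c3)[C@H](CO)[C@@H](c3ccc(O)c(OC)c3)O4)cc(OC)c2O)ccc1O | target

Step count and risks

Total step count: 20. Longest linear sequence: 11 steps (steps 1–4, 6, 8–11, 19, 20, from compound 1).

Steps most likely to fail: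

1. Step 14. The magnesium-catalysed anti-aldol may show poor or reversed facial selectivity with the bulky, acidic ortho-silyloxy arylacetyl imide, and the aldolate may revert by retro-aldol cleavage before silylation. The fallback sets out from 18 and comes back at 22. Palladium-catalysed ketone α-arylation (Pd2(dba)3, Xantphos, K3PO4, toluene, 80 °C) would couple 18 with 1-[3-methoxy-4-(triisopropylsilyloxy)phenyl]ethan-1-one F1, itself made from acetovanillone with i-Pr3SiCl and imidazole, to give the deoxybenzoin methyl 4-[(tert-butyldimethylsilyl)oxy]-3-methoxy-5-{2-[3-methoxy-4-(triisopropylsilyloxy)phenyl]-2-oxoethyl}benzoate F2. α-Methylenation (paraformaldehyde, diisopropylammonium trifluoroacetate, THF, reflux) would then give the 1,2-diarylpropenone methyl 4-[(tert-butyldimethylsilyl)oxy]-3-methoxy-5-{3-[3-methoxy-4-(triisopropylsilyloxy)phenyl]-3-oxoprop-1-en-2-yl}benzoate F3. Corey–Bakshi–Shibata reduction (Me-CBS oxazaborolidine as the enantiomer chosen for the (3R) product, BH3·SMe2, the 1-arylvinyl group taken as the larger substituent) should give the (R)-allylic alcohol methyl 4-[(tert-butyldimethylsilyl)oxy]-3-{(3R)-3-hydroxy-3-[3-methoxy-4-(triisopropylsilyloxy)phenyl]prop-1-en-2-yl}-5-methoxybenzoate F4. Hydroboration with 9-BBN and oxidation with NaBO3, anti-selective for 1,1-disubstituted allylic alcohols through allylic strain control, should give the anti diol 22.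

2. Step 6. The imide zinc enolate may decompose (loss of the oxazolidinone, self-condensation) or transmetalate too slowly to the ortho-alkoxy arylpalladium bromide, so the cross-coupling may stall. The fallback sets out from 6 and comes back at 9. Coupling of 6 with the Reformatsky reagent of benzyl bromoacetate (Zn, THF; Pd(dba)2, P(t-Bu)3) would give benzyl [3-methoxy-2-(methoxymethoxy)-5-{[(3R)-5-oxooxolan-3-yl]methyl}phenyl]acetate F5. Hydrogenolysis (H2, Pd/C, EtOAc) would give the arylacetic acid [3-methoxy-2-(methoxymethoxy)-5-{[(3R)-5-oxooxolan-3-yl]methyl}phenyl]acetic acid F6. N-Acylation of (S)-4-benzyl-1,3-oxazolidin-2-one with F6 through its mixed pivalic anhydride (pivaloyl chloride, Et3N, LiCl, THF) would give 9.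

3. Step 9. Loss of the acidic C3 proton from the benzylic cation (elimination to a stilbene-type acrylimide) or acyl transfer from the imide to the liberated phenol may outrun ring closure. The fallback sets out from 13 and comes back at 15, reversing the order of reduction and cyclisation. NaBH4 (THF/H2O, 0 °C) would remove the auxiliary first to give (4R)-4-{[3-{(1S,2R)-1,3-dihydroxy-1-[3-methoxy-4-(triisopropylsilyloxy)phenyl]propan-2-yl}-5-methoxy-4-(methoxymethoxy)phenyl]methyl}oxolan-2-one F7. Acid (CF3CO2H or TsOH, CH2Cl2, 0 °C) would then close the trans-dihydrobenzofuran on a substrate that has neither an acidic α-proton nor an acyl group, giving 15 directly.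

Further compounds

F1 | step 14 | 1-[3-methoxy-4-(triisopropylsilyloxy)phenyl]ethan-1-one | CC(=O)c1ccc(O[Si](C(C)C)(C(C)C)C(C)C)c(OC)c1
F2 | step 14 | methyl 4-[(tert-butyldimethylsilyl)oxy]-3-methoxy-5-{2-[3-methoxy-4-(triisopropylsilyloxy)phenyl]-2-oxoethyl}benzoate | COC(=O)c1cc(CC(=O)c2ccc(O[Si](C(C)C)(C(C)C)C(C)C)c(OC)c2)c(O[Si](C)(C)C(C)(C)C)c(OC)c1
F3 | step 14 | methyl 4-[(tert-butyldimethylsilyl)oxy]-3-methoxy-5-{3-[3-methoxy-4-(triisopropylsilyloxy)phenyl]-3-oxoprop-1-en-2-yl}benzoate | COC(=O)c1cc(C(=C)C(=O)c2ccc(O[Si](C(C)C)(C(C)C)C(C)C)c(OC)c2)c(O[Si](C)(C)C(C)(C)C)c(OC)c1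
F4 | step 14 | methyl 4-[(tert-butyldimethylsilyl)oxy]-3-{(3R)-3-hydroxy-3-[3-methoxy-4-(triisopropylsilyloxy)phenyl]prop-1-en-2-yl}-5-methoxybenzoate | COC(=O)c1cc(C(=C)[C@H](O)c2ccc(O[Si](C(C)C)(C(C)C)C(C)C)c(OC)c2)c(O[Si](C)(C)C(C)(C)C)c(OC)c1
F5 | step 6 | benzyl [3-methoxy-2-(methoxymethoxy)-5-{[(3R)-5-oxooxolan-3-yl]methyl}phenyl]acetate | COCOc1c(CC(=O)OCc2ccccc2)cc(C[C@H]2COC(=O)C2)cc1OC
F6 | step 6 | [3-methoxy-2-(methoxymethoxy)-5-{[(3R)-5-oxooxolan-3-yl]methyl}phenyl]acetic acid | COCOc1c(CC(=O)O)cc(C[C@H]2COC(=O)C2)cc1OC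
F7 | step 9 | (4R)-4-{[3-{(1S,2R)-1,3-dihydroxy-1-[3-methoxy-4-(triisopropylsilyloxy)phenyl]propan-2-yl}-5-methoxy-4-(methoxymethoxy)phenyl]methyl}oxolan-2-one | OC[C@@H](c1cc(C[C@H]2COC(=O)C2)cc(OC)c1OCOC)[C@H](O)c1ccc(O[Si](C(C)C)(C(C)C)C(C)C)c(OC)c1
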